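**Retrosynthetic overview**

1. Target ⇐ (3R)-3-aryl-7-silyloxychroman-2-one 15 by reduction of the lactone C2=O to CH2 and removal of TIPS/MOM; the 1,1-dimethylallyl group is installed early by aromatic Claisen rearrangement of the gallacetophenone 4-O-prenyl ether.
2. Key disconnection: the six-membered ring O1–C2–C3–C4–C4a–C8a is not closed as such; it comes by one-atom ring expansion of the five-membered dihydrofuran ring of racemic 2-aryl-2-formyl-2,3-dihydrobenzofuran 14 (carbene-catalysed redox ring expansion, C3–H set by enantioselective protonation).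
3. Enabling feature: in 14 the aldehyde carbon (future C2) sits on the quaternary ring carbon (future C3) that carries both the ring oxygen O1 and the B-ring aryl. O1 is thus a phenoxide leaving group α to the carbene-bound carbonyl, and it stays tethered through C4 and the A ring so that it re-closes on the acyl carbon as a six-membered lactone. The old centre is erased, so 14 may be racemic.
4. 14 ⇐ epoxidation/5-exo phenol capture of 2-(2-arylallyl)phenol 11 ⇐ Wittig ⇐ o-hydroxybenzyl aryl ketone 10 ⇐ Pd α-arylation of B-ring acetophenone 7 with bromophenol 9.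
5. Ring order: both benzene rings are bought; dihydrofuran ring (step 8) → ring-expanded dihydropyranone (step 10) → chroman (step 11).

Key step: step 10

Remark on the chemistry: the given SMILES corresponds to the (3R)-isoflavan (C2 > aryl > C4 > H). Both antipodes of the triazolium precatalyst are accessible, so the required sense of induction is obtained by choosing the catalyst enantiomer.
Abbreviations: Ar = 2-methoxy-3,4-bis(methoxymethoxy)-5-(2-methylbut-3-en-2-yl)phenyl; MOM = methoxymethyl; TIPS = tri(propan-2-yl)silyl.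

**Route**

Step 1
Reactants: 1 gallacetophenone [1-(2,3,4-trihydroxyphenyl)ethan-1-one]; 2 prenyl bromide (1-bromo-3-methylbut-2-ene)
Product: 3 1-{2,3-dihydroxy-4-[(3-methylbut-2-en-1-yl)oxy]phenyl}ethan-1-one
Conditions: 2 (1.05 equiv), NaHCO3, DMF, 40 °C
Reagents that add atoms: none
Why: Williamson etherification; the 4-OH (para to the acetyl group) is the most acidic and the only unhindered, non-chelated phenol under bicarbonate, so mono-O-prenylation at O4 should dominate over O3 and the hydrogen-bonded O2.

Step 2
Reactants: 3 1-{2,3-dihydroxy-4-[(3-methylbut-2-en-1-yl)oxy]phenyl}ethan-1-one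
Product: 5 1-[2,3,4-trihydroxy-5-(2-methylbut-3-en-2-yl)phenyl]ethan-1-one, via Claisen dienone 4 (not isolated)
Conditions: EtOH–H2O (4:1), 130 °C, sealed tube, argon
Reagents that add atoms: none
Why: Aromatic Claisen rearrangement ([3,3]) transfers the prenyl unit with allylic inversion (giving the 1,1-dimethylallyl group) to C5, the only ortho position bearing hydrogen, and dienone 4 re-aromatises by enolisation; the aqueous medium accelerates the shift so that it should run below the temperature at which the product phenol adds to its own double bond.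

Step 3
Reactants: 5 1-[2,3,4-trihydroxy-5-(2-methylbut-3-en-2-yl)phenyl]ethan-1-one
Product: 6 1-[2-hydroxy-3,4-bis(methoxymethoxy)-5-(2-methylbut-3-en-2-yl)phenyl]ethan-1-one
Conditions: MOMCl (2.4 equiv), iPr2NEt, CH2Cl2, 0 °C → rt
Reagents that add atoms: chloromethyl methyl ether (MOMCl), COCCl
Why: O-Alkylation (acetal formation) under amine base takes the two non-chelated phenols, while the 2-OH stays locked in its hydrogen bond to the ketone.

Step 4
Reactants: 6 1-[2-hydroxy-3,4-bis(methoxymethoxy)-5-(2-methylbut-3-en-2-yl)phenyl]ethan-1-one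
Product: 7 1-[2-methoxy-3,4-bis(methoxymethoxy)-5-(2-methylbut-3-en-2-yl)phenyl]ethan-1-one (Ar–CO–CH3)
Conditions: MeI, K2CO3, DMF, 40 °C
Reagents that add atoms: iodomethane, CI
Why: Williamson methylation of the remaining chelated phenol under carbonate/DMF; carbonate is too weak to enolise the ketone, so no C-methylation is expected.

Step 5
Reactants: 8 4-bromoresorcinol (4-bromobenzene-1,3-diol)
Product: 9 2-bromo-5-{[tri(propan-2-yl)silyl]oxy}phenol
Conditions: TIPSCl (1.0 equiv), imidazole, CH2Cl2–DMF, 0 °C
Reagents that add atoms: chlorotri(propan-2-yl)silane (TIPSCl), CC(C)[Si](Cl)(C(C)C)C(C)C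
Why: Silylation with the bulky TIPSCl is sterically controlled and should take the hydroxyl para to bromine, leaving the hindered ortho-bromo phenol (the future O1) free.

Step 6
Reactants: 7 Ar–CO–CH3; 9 2-bromo-5-{[tri(propan-2-yl)silyl]oxy}phenol
Product: 10 1-Ar-2-(2-hydroxy-4-{[tri(propan-2-yl)silyl]oxy}phenyl)ethan-1-one (in equilibrium with its cyclic hemiketal)
Conditions: Pd2(dba)3 (2.5 mol %), 2-(di-tert-butylphosphino)-1,1'-binaphthyl, NaOtBu (2.5 equiv), toluene, 80 °C; aq. NH4Cl work-up
Reagents that add atoms: none
Why: Pd-catalysed α-arylation of a methyl ketone enolate tolerates free o-bromophenols when an extra equivalent of base is used and should stop at mono-arylation with an ortho-substituted aryl bromide; acid-free work-up avoids cyclodehydration to the 2-arylbenzofuran.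

Step 7
Reactants: 10 1-Ar-2-(2-hydroxy-4-{[tri(propan-2-yl)silyl]oxy}phenyl)ethan-1-one
Product: 11 2-(2-Ar-prop-2-en-1-yl)-5-{[tri(propan-2-yl)silyl]oxy}phenol
Conditions: Ph3PCH3Br (3.5 equiv), KOtBu (3.3 equiv), THF, 0 → 50 °C
Reagents that add atoms: methyltriphenylphosphonium bromide, C[P+](c1ccccc1)(c1ccccc1)c1ccccc1.[Br-]
Why: Wittig methylenation with excess ylide (one equivalent is consumed by the phenol) converts the ketone, which is drawn from its enolate/hemiketal equilibria, into the 1,1-disubstituted alkene.

Step 8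
Reactants: 11 2-(2-Ar-prop-2-en-1-yl)-5-{[tri(propan-2-yl)silyl]oxy}phenol
Product: 13 rac-(2-Ar-6-{[tri(propan-2-yl)silyl]oxy}-2,3-dihydro-1-benzofuran-2-yl)methanol, via epoxide 12 (not isolated)
Conditions: mCPBA (1.05 equiv), NaHCO3, CH2Cl2, 0 °C; then PPTS (cat.), 0 °C
Reagents that add atoms: 3-chloroperoxybenzoic acid (mCPBA), OOC(=O)c1cccc(Cl)c1
Why: Prilezhaev epoxidation should occur at the electron-rich 1,1-disubstituted styrene much faster than at the hindered monosubstituted vinyl group, and epoxide 12 is opened by the neighbouring phenol at the tertiary benzylic carbon (5-exo, Markovnikov, cation stabilised by the o-methoxy/p-alkoxy aryl); the new quaternary centre forms as a racemate, which is intended because step 10 erases it.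

Step 9
Reactants: 13 rac-(2-Ar-6-{[tri(propan-2-yl)silyl]oxy}-2,3-dihydro-1-benzofuran-2-yl)methanol
Product: 14 rac-2-Ar-6-{[tri(propan-2-yl)silyl]oxy}-2,3-dihydro-1-benzofuran-2-carbaldehyde
Conditions: Dess–Martin periodinane, NaHCO3, CH2Cl2, rt
Reagents that add atoms: none
Why: Dess–Martin oxidation of a primary neopentyl-type alcohol gives an aldehyde without α-hydrogen, which cannot enolise; the bicarbonate buffer protects the MOM acetals.

Step 10
Reactants: 14 rac-2-Ar-6-{[tri(propan-2-yl)silyl]oxy}-2,3-dihydro-1-benzofuran-2-carbaldehyde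
Product: 15 (3R)-3-Ar-7-{[tri(propan-2-yl)silyl]oxy}-3,4-dihydro-2H-1-benzopyran-2-one
Conditions: chiral aminoindanol-derived bicyclic N-C6F5 triazolium tetrafluoroborate (10 mol %, antipode chosen for R), iPr2NEt (10 mol %), toluene, 4 Å MS, rt
Reagents that add atoms: none
Why: Proposed new method: the triazolylidene adds to the aldehyde, the Breslow intermediate expels the ring oxygen O1 from the quaternary α-carbon as a phenoxide (opening the five-membered ring and erasing the racemic centre), the resulting azolium enolate is protonated on carbon, and the tethered phenoxide then attacks the acyl azolium to close the six-membered lactone and release the carbene. The closest known reactions are the achiral carbene-catalysed ring expansion of oxacycloalkane-2-carbaldehydes to lactones and the carbene-controlled enantioselective protonation of α-aryl-α-alkyl azolium enolates generated from α-halo aldehydes or aryl alkyl ketenes; their combination on a quaternary α-aryl-α-aryloxy aldehyde has not been shown. The lactone ring closes by 6-exo-trig acyl substitution of O1 at the acyl azolium carbon. The only stereocentre, C3, is created in the C-protonation of the azolium enolate, whose two faces are differentiated by the aminoindanol backbone of the catalyst. The step needs enantioface selectivity in this proton transfer and no racemisation of the α-aryl aryl ester afterwards; the substoichiometric weak base, the non-polar solvent and the electron-rich aryl group (lower C–H acidity) should secure the latter, and the absence of α-hydrogen together with the good phenoxide leaving group should channel the Breslow intermediate into ring opening and away from benzoin-type pathways.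

Step 11
Reactants: 15 (3R)-3-Ar-7-{[tri(propan-2-yl)silyl]oxy}-3,4-dihydro-2H-1-benzopyran-2-one
Product: 17 tri(propan-2-yl){[(3R)-3-Ar-3,4-dihydro-2H-1-benzopyran-7-yl]oxy}silane, via lactol 16 (not isolated)
Conditions: DIBAL-H (1.1 equiv), CH2Cl2, −78 °C; then Et3SiH, BF3·OEt2, −78 → −40 °C
Reagents that add atoms: none
Why: Partial reduction of the aryl lactone by DIBAL-H at −78 °C stops at the lactol stage, and Lewis acid-promoted ionic hydrogenation (Et3SiH/BF3·OEt2) of the derived cyclic oxocarbenium ion gives the cyclic ether with the ring intact; C3 is not involved as long as the low temperature keeps the ring-opened α-aryl aldehyde and the 4H-chromene enol ether from forming.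

Step 12
Reactants: 17 tri(propan-2-yl){[(3R)-3-Ar-3,4-dihydro-2H-1-benzopyran-7-yl]oxy}silane
Product: 19 4-[(3R)-7-hydroxy-3,4-dihydro-2H-1-benzopyran-3-yl]-3-methoxy-6-(2-methylbut-3-en-2-yl)benzene-1,2-diol (CNP0167796.1), via desilylated phenol 18 (not isolated)
Conditions: TBAF (1.1 equiv), THF, 0 °C; then 3 M HCl, MeOH, 40 °C, argon
Reagents that add atoms: none
Why: Fluoride cleaves the aryl silyl ether and dilute methanolic HCl then removes both MOM groups by acetal exchange; the ortho-(1,1-dimethylallyl)phenol motif should tolerate dilute acid at this temperature, and the C3 stereocentre is not affected.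

**Compound list**

1 | gallacetophenone, 1-(2,3,4-trihydroxyphenyl)ethan-1-one | CC(=O)c1ccc(O)c(O)c1O | starting material
2 | prenyl bromide, 1-bromo-3-methylbut-2-ene | CC(C)=CCBr | starting material
3 | 1-{2,3-dihydroxy-4-[(3-methylbut-2-en-1-yl)oxy]phenyl}ethan-1-one | CC(=O)c1ccc(OCC=C(C)C)c(O)c1O | intermediate
4 | Claisen dienone, 4-acetyl-2,3-dihydroxy-6-(2-methylbut-3-en-2-yl)cyclohexa-2,4-dien-1-one | CC(=O)C1=CC(C(C)(C)C=C)C(=O)C(O)=C1O | intermediate
5 | 1-[2,3,4-trihydroxy-5-(2-methylbut-3-en-2-yl)phenyl]ethan-1-one | CC(=O)c1cc(C(C)(C)C=C)c(O)c(O)c1O | intermediate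
6 | 1-[2-hydroxy-3,4-bis(methoxymethoxy)-5-(2-methylbut-3-en-2-yl)phenyl]ethan-1-one | CC(=O)c1cc(C(C)(C)C=C)c(OCOC)c(OCOC)c1O | intermediate
7 | 1-[2-methoxy-3,4-bis(methoxymethoxy)-5-(2-methylbut-3-en-2-yl)phenyl]ethan-1-one | CC(=O)c1cc(C(C)(C)C=C)c(OCOC)c(OCOC)c1OC | intermediate
8 | 4-bromoresorcinol, 4-bromobenzene-1,3-diol | Oc1ccc(Br)c(O)c1 | starting material
9 | 2-bromo-5-{[tri(propan-2-yl)silyl]oxy}phenol | Oc1cc(O[Si](C(C)C)(C(C)C)C(C)C)ccc1Br | intermediate
10 | 1-Ar-2-(2-hydroxy-4-{[tri(propan-2-yl)silyl]oxy}phenyl)ethan-1-one | O=C(Cc1ccc(O[Si](C(C)C)(C(C)C)C(C)C)cc1O)c1cc(C(C)(C)C=C)c(OCOC)c(OCOC)c1OC | intermediate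
11 | 2-(2-Ar-prop-2-en-1-yl)-5-{[tri(propan-2-yl)silyl]oxy}phenol | C=C(Cc1ccc(O[Si](C(C)C)(C(C)C)C(C)C)cc1O)c1cc(C(C)(C)C=C)c(OCOC)c(OCOC)c1OC | intermediate
12 | epoxide, rac-2-[(2-Ar-oxiran-2-yl)methyl]-5-{[tri(propan-2-yl)silyl]oxy}phenol | Oc1cc(O[Si](C(C)C)(C(C)C)C(C)C)ccc1CC1(CO1)c1cc(C(C)(C)C=C)c(OCOC)c(OCOC)c1OC | intermediate
13 | rac-(2-Ar-6-{[tri(propan-2-yl)silyl]oxy}-2,3-dihydro-1-benzofuran-2-yl)methanol | OCC1(Cc2ccc(O[Si](C(C)C)(C(C)C)C(C)C)cc2O1)c1cc(C(C)(C)C=C)c(OCOC)c(OCOC)c1OC | intermediate
14 | rac-2-Ar-6-{[tri(propan-2-yl)silyl]oxy}-2,3-dihydro-1-benzofuran-2-carbaldehyde | O=CC1(Cc2ccc(O[Si](C(C)C)(C(C)C)C(C)C)cc2O1)c1cc(C(C)(C)C=C)c(OCOC)c(OCOC)c1OC | intermediate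
15 | (3R)-3-Ar-7-{[tri(propan-2-yl)silyl]oxy}-3,4-dihydro-2H-1-benzopyran-2-one | O=C1Oc2cc(O[Si](C(C)C)(C(C)C)C(C)C)ccc2C[C@@H]1c1cc(C(C)(C)C=C)c(OCOC)c(OCOC)c1OC | intermediate
16 | lactol, (3R)-3-Ar-7-{[tri(propan-2-yl)silyl]oxy}-3,4-dihydro-2H-1-benzopyran-2-ol (both C2 epimers) | OC1Oc2cc(O[Si](C(C)C)(C(C)C)C(C)C)ccc2C[C@@H]1c1cc(C(C)(C)C=C)c(OCOC)c(OCOC)c1OC | intermediate
17 | tri(propan-2-yl){[(3R)-3-Ar-3,4-dihydro-2H-1-benzopyran-7-yl]oxy}silane | C1Oc2cc(O[Si](C(C)C)(C(C)C)C(C)C)ccc2C[C@@H]1c1cc(C(C)(C)C=C)c(OCOC)c(OCOC)c1OC | intermediate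
18 | desilylated phenol, (3R)-3-Ar-3,4-dihydro-2H-1-benzopyran-7-ol | C1Oc2cc(O)ccc2C[C@@H]1c1cc(C(C)(C)C=C)c(OCOC)c(OCOC)c1OC | intermediate
19 | 4-[(3R)-7-hydroxy-3,4-dihydro-2H-1-benzopyran-3-yl]-3-methoxy-6-(2-methylbut-3-en-2-yl)benzene-1,2-diol | C1Oc2cc(O)ccc2C[C@@H]1c1cc(C(C)(C)C=C)c(O)c(O)c1OC | target

**Step count and risks**

Total step count: 12. Longest linear sequence: 11 steps (steps 1–4 and 6–12); step 5 is the only branch step.

Steps most likely to fail:

1. Step 10 (bears the label). What may go wrong: slow addition of the carbene to the hindered quaternary aldehyde, insufficient facial discrimination in the proton transfer to the azolium enolate, or base-mediated racemisation of the lactone after it has formed. Fallback with known chemistry: it sets out from aldehyde 14. The ring expansion is run with an achiral carbene (N-mesityl imidazolinium chloride, DBU cat., CH2Cl2, rt), which should give the racemic lactone F1. F1, whose C3–H is labile under alkoxide, is then hydrogenated under dynamic kinetic resolution (Ir–SpiroPAP catalyst, KOtBu, H2, n-PrOH), a carbonyl-selective reduction that should leave the vinyl group alone, to the (R)-configured diol F2. F2 is closed by Mitsunobu etherification (PPh3, DIAD, THF, 0 °C) to chroman 17, where the route is rejoined before step 12.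

2. Step 11. What may go wrong: loss of configurational integrity at C3 through ring opening of the lactol to the α-aryl aldehyde and enolisation, or through deprotonation of the oxocarbenium ion to the 4H-chromene and reprotonation; partial MOM loss under BF3 would be harmless because step 12 removes these groups anyway. Fallback: it sets out from lactone 15, which is reduced with LiBH4 (THF, 0 °C) to the diol F3 (the same compound as F2). F3 is closed by Mitsunobu etherification (PPh3, DIAD, THF, 0 °C) to chroman 17, where the route is rejoined. This avoids every aldehyde-level and cationic intermediate, at the cost of opening and re-closing the ring.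

3. Step 8. What may go wrong: competing epoxidation of the 1,1-dimethylallyl double bond or oxidation of the electron-rich phenol by the peracid, and semipinacol (Meinwald) opening of the epoxide before the phenol captures the benzylic cation. Fallback: it sets out from ketone 10 and bypasses alkene 11. Corey–Chaykovsky epoxidation with dimethylsulfonium methylide (Me3S+ I−, NaH, DMSO–THF, 0 °C) should give epoxide 12 directly, without any oxidant. Buffered work-up followed by PPTS (CH2Cl2, 0 °C) closes the ring to alcohol 13, where the route is rejoined. No new compound arises.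

Further compounds
F1 | step 10 | rac-3-Ar-7-{[tri(propan-2-yl)silyl]oxy}-3,4-dihydro-2H-1-benzopyran-2-one | O=C1Oc2cc(O[Si](C(C)C)(C(C)C)C(C)C)ccc2CC1c1cc(C(C)(C)C=C)c(OCOC)c(OCOC)c1OC
F2 | step 10 | 2-[(2R)-2-Ar-3-hydroxypropyl]-5-{[tri(propan-2-yl)silyl]oxy}phenol | OC[C@H](Cc1ccc(O[Si](C(C)C)(C(C)C)C(C)C)cc1O)c1cc(C(C)(C)C=C)c(OCOC)c(OCOC)c1OC
F3 | step 11 | 2-[(2R)-2-Ar-3-hydroxypropyl]-5-{[tri(propan-2-yl)silyl]oxy}phenol | OC[C@H](Cc1ccc(O[Si](C(C)C)(C(C)C)C(C)C)cc1O)c1cc(C(C)(C)C=C)c(OCOC)c(OCOC)c1OC
F0 | step 8 | none | none
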